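**Retrosynthetic overview**
1. Endgame: the C10 angelate and the C6 benzoate are put on a free triol last. The C4 carbinol comes from i‑PrMgCl addition to a C4 ketone, and the C1 methyl from cuprate addition to a ring‑fusion enone C4(=O)–C5=C1.
2. Key disconnection: ring B (C1–C2–C3–C4–C5) of that enone is cut in the Pauson–Khand sense into an alkyne C1≡C5, a vinyl group C2=C3 and CO (C4). The bonds C1–C2, C3–C4 and C4–C5 form in one operation.
3. Enabling feature: C1 and C5 are the adjacent atoms shared by seven‑membered ring A and five‑membered ring B, so they can be a cycloheptyne stored as its Co2(CO)6 complex, and C4 carries oxygen because it is the CO carbon. The C10 oxygen sits next to C1 on the face of C2, so it can hold the vinyl group through an O–SiMe2 tether. The tether fixes the regiochemistry and then falls off, because silicon ends up γ to the enone carbonyl.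
4. Ring A comes from ring‑closing metathesis (C8=C9) of the cobalt‑bent open‑chain dienyne. Its two carbinol centres come from a Keck methallylation (C6) and a zinc–ProPhenol alkynylation of acrolein (C10).
5. Ring order: ring A (step 6), then ring B together with a temporary oxasilolane (step 8).

Key step: step 8

Remark on locants: daucane numbering is used. C1 is the quaternary ring‑fusion carbon (methyl C15), C2/C3 the ring CH2CH2, C4 the carbinol carbon bearing isopropyl, and C5 the ring‑fusion CH. C6 is the benzoyloxy carbon, C7 a CH2, C8=C9 the ring alkene (methyl C14 on C8), and C10 the angeloyloxy carbon. The α face carries H‑5, the C6 and C10 oxygens, C2 and the isopropyl group. The β face carries C15 and the C4 hydroxyl.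
Assumption: (S,S)‑ProPhenol is taken to deliver the alkynyl group to the Si face of acrolein. Should the sense be the opposite, the (R,R) ligand is used and nothing else changes.

Step 1
Reactants: 1 3‑(trimethylsilyl)prop‑2‑ynal; 2 tributyl(2‑methylprop‑2‑en‑1‑yl)stannane
Product: 3 (3S)‑5‑methyl‑1‑(trimethylsilyl)hex‑5‑en‑1‑yn‑3‑ol
Conditions: (S)‑BINOL (10 mol %), Ti(OiPr)4 (10 mol %), 4 Å MS, CH2Cl2, −20 °C; aq NaHCO3
Reagents that add atoms: none
Why: Keck catalytic asymmetric allylation with a methallylstannane, in which the (S)‑BINOL–titanium Lewis acid should leave the Si face of the ynal open and so set C6 as (S).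

Step 2
Reactants: 3 (3S)‑5‑methyl‑1‑(trimethylsilyl)hex‑5‑en‑1‑yn‑3‑ol
Product: 4 (3S)‑3‑[(tert‑butyldimethylsilyl)oxy]‑5‑methyl‑1‑(trimethylsilyl)hex‑5‑en‑1‑yne
Conditions: TBSCl, imidazole, DMF, rt
Reagents that add atoms: tert‑butyldimethylsilyl chloride, CC(C)(C)[Si](C)(C)Cl
Why: Standard silyl ether protection of the secondary alcohol, which does not touch the C6 centre and survives every step up to step 11.

Step 3
Reactants: 4 (3S)‑3‑[(tert‑butyldimethylsilyl)oxy]‑5‑methyl‑1‑(trimethylsilyl)hex‑5‑en‑1‑yne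
Product: 5 (3S)‑3‑[(tert‑butyldimethylsilyl)oxy]‑5‑methylhex‑5‑en‑1‑yne
Conditions: K2CO3 (0.2 equiv), MeOH, 0 °C
Reagents that add atoms: none
Why: Methanolysis of the C(sp)–SiMe3 bond is far faster than cleavage of a secondary TBS ether, so only the alkyne terminus should be freed.

Step 4
Reactants: 5 (3S)‑3‑[(tert‑butyldimethylsilyl)oxy]‑5‑methylhex‑5‑en‑1‑yne; 6 acrolein
Product: 7 (3R,6S)‑6‑[(tert‑butyldimethylsilyl)oxy]‑8‑methylnona‑1,8‑dien‑4‑yn‑3‑ol
Conditions: (S,S)‑ProPhenol (20 mol %), Me2Zn, Ph3PO (40 mol %), toluene, 4 °C; aq NH4Cl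
Reagents that add atoms: none
Why: Catalytic asymmetric zinc–ProPhenol alkynylation of an enal, in which the dinuclear zinc catalyst should deliver the metalated alkyne to the Si face of acrolein and set C10 as (R) under reagent control, the C6 centre four atoms away having no say.

Step 5
Reactants: 7 (3R,6S)‑6‑[(tert‑butyldimethylsilyl)oxy]‑8‑methylnona‑1,8‑dien‑4‑yn‑3‑ol
Product: 8 hexacarbonyldicobalt complex of 7 (Co2(CO)6 bridging the C1≡C5 alkyne)
Conditions: Co2(CO)8, CH2Cl2, rt
Reagents that add atoms: dicobalt octacarbonyl, O=C=[Co](=C=O)(=C=O)(=C=O)[Co](=C=O)(=C=O)(=C=O)=C=O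
Why: Alkyne complexation by Co2(CO)8 is selective for the triple bond over the alkenes and the hydroxyl and turns the linear unit into a bent one, with no change at C6 or C10.

Step 6
Reactants: 8 hexacarbonyldicobalt complex of 7
Product: 9 hexacarbonyldicobalt complex of (1R,4S)‑4‑[(tert‑butyldimethylsilyl)oxy]‑6‑methylcyclohept‑6‑en‑2‑yn‑1‑ol
Conditions: second‑generation Grubbs catalyst (10 mol %), CH2Cl2, 40 °C
Reagents that add atoms: none
Why: Ring‑closing metathesis of a cobalt‑complexed dienyne, a known entry to seven‑ to nine‑membered cycloalkyne complexes, should close ring A at C8=C9 because the cluster brings the vinyl and methallyl ends together; the vinylsilane is still absent on purpose, since it would close onto the C9 vinyl group.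

Step 7
Reactants: 9 hexacarbonyldicobalt complex of the cycloheptenynol; 10 chloro(ethenyl)dimethylsilane
Product: 11 ethenyldimethylsilyl ether of 9 (at the C10 oxygen)
Conditions: imidazole, CH2Cl2, 0 °C
Reagents that add atoms: none
Why: Silyl ether formation at the only free hydroxyl hangs the two‑carbon unit C2=C3 on the α‑oriented C10 oxygen, three atoms away from C1.

Step 8
Reactants: 11 ethenyldimethylsilyl ether of 9
Product: 13 (4R,8S)‑8‑[(tert‑butyldimethylsilyl)oxy]‑4‑hydroxy‑6‑methyl‑3,4,7,8‑tetrahydroazulen‑1(2H)‑one, via siloxane tricycle 12 (not isolated)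
Conditions: MeCN–H2O (99:1), 80 °C, argon
Reagents that add atoms: none
Why: Loss of one CO lets the tethered vinyl group bind to cobalt, insert into the Co–C1 bond (C1–C2), take up CO at C3 (C3–C4) and reductively eliminate onto C5 (C4–C5), which is an intramolecular Pauson–Khand [2+2+1] reaction of a preformed complex; the closest known cases are Pauson–Khand closures on medium‑ring cobalt–alkyne complexes and the vinylsilyl‑ether variant in wet acetonitrile, in which a vinylsilane stands in for ethylene. Ring B closes as the cyclopentenone of the [2+2+1] event, and the temporary oxasilolane (C1, C2, Si, O, C10) closes in the exo mode usual for a 1,6‑enyne. The only new stereocentre, C2 in 12, is fixed by the tether (silicon must lie on the face of the C10 oxygen) and is erased again: silicon in 12 is γ to the enone carbonyl (a vinylogous α‑silyl ketone), so water should open the strained siloxane, C–Si heterolysis should give the dienol, and reprotonation at C2 should restore the conjugated enone 13 with C2 and C3 as plain CH2 groups and the C10 hydroxyl free. The selectivity needed is regiochemical (alkene to C1, CO to C5), because the two alkyne carbons bear almost identical CH(O–Si) groups that free ethylene could not tell apart, and the C10–O–Si tether secures it since only C1 can be reached in a five‑membered closure. Chemoselectivity follows from geometry, as the ring alkene C8=C9 lies in the same seven‑membered ring as the alkyne and cannot span the cluster. The cluster is also what makes the precursor possible at all, because it bends C10–C1–C5–C6 to roughly 140° and so stores a cycloheptyne in stable form.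

Step 9
Reactants: 13 (4R,8S)‑8‑[(tert‑butyldimethylsilyl)oxy]‑4‑hydroxy‑6‑methyl‑3,4,7,8‑tetrahydroazulen‑1(2H)‑one
Product: 15 (3aS,4R,8S,8aS)‑8‑[(tert‑butyldimethylsilyl)oxy]‑4‑hydroxy‑3a,6‑dimethyl‑3,3a,4,7,8,8a‑hexahydroazulen‑1(2H)‑one, via bis‑silyl ether 14 (not isolated)
Conditions: Me2CuLi (from MeLi, CuI), TMSCl, Et2O–THF, −78 to −20 °C; then citric acid, THF–H2O, 0 °C
Reagents that add atoms: methyllithium, C[Li]; chlorotrimethylsilane, C[Si](C)(C)Cl
Why: TMSCl‑accelerated organocuprate 1,4‑addition should bring the methyl group to C1 from the β face, anti to the C10 and C6 oxygen substituents, while trapping as the silyl enol ether blocks β‑elimination of the C6 silyloxy group; mild hydrolysis, after the C10 TMS ether has fallen off, should then protonate C5 from the α face (opposite the axial angular methyl and guided by hydrogen bonding to the two α oxygens) to give the trans‑fused ketone under non‑equilibrating conditions.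

Step 10
Reactants: 15 trans‑fused ketone
Product: 16 (1S,4R,5S,6S,10R)‑6‑O‑(tert‑butyldimethylsilyl)dauc‑8‑ene‑4,6,10‑triol
Conditions: i‑PrMgCl (excess), LaCl3·2LiCl (30 mol %), THF, −78 to 0 °C; aq NH4Cl
Reagents that add atoms: isopropylmagnesium chloride, CC(C)[Mg]Cl
Why: Lanthanide‑assisted Grignard 1,2‑addition, which suppresses enolisation, should attack the C4 ketone from the α face next to H‑5, because the β face of ring B carries C6 on the adjacent carbon and the 1,3‑related C15 methyl, so that C4 is set with hydroxyl β and isopropyl α.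

Step 11
Reactants: 16 (1S,4R,5S,6S,10R)‑6‑O‑(tert‑butyldimethylsilyl)dauc‑8‑ene‑4,6,10‑triol
Product: 17 (1S,4R,5S,6S,10R)‑dauc‑8‑ene‑4,6,10‑triol
Conditions: TBAF, THF, rt
Reagents that add atoms: none
Why: Fluoride cleavage of the single silyl ether should proceed without risk, since no base‑ or fluoride‑sensitive group is left in the molecule.

Step 12
Reactants: 17 (1S,4R,5S,6S,10R)‑dauc‑8‑ene‑4,6,10‑triol
Product: 18 (1S,4R,5S,6S,10R)‑6‑O‑benzoyldauc‑8‑ene‑4,6,10‑triol
Conditions: BzCl (1.05 equiv), pyridine, CH2Cl2, −20 to 0 °C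
Reagents that add atoms: benzoyl chloride, O=C(Cl)c1ccccc1
Why: Site‑selective acylation should take the C6 hydroxyl, which is flanked by a CH and a CH2, before the neopentyl‑type pseudo‑axial C10 hydroxyl next to quaternary C1 and the tertiary C4 hydroxyl.

Step 13
Reactants: 18 (1S,4R,5S,6S,10R)‑6‑O‑benzoyldauc‑8‑ene‑4,6,10‑triol; 19 angelic acid
Product: 21 (3R,3aS,4S,8R,8aS)‑4‑(benzoyloxy)‑3‑hydroxy‑6,8a‑dimethyl‑3‑(propan‑2‑yl)‑1,2,3,3a,4,5,8,8a‑octahydroazulen‑8‑yl (2Z)‑2‑methylbut‑2‑enoate, via mixed anhydride 20 (not isolated)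
Conditions: 19, 2,4,6‑trichlorobenzoyl chloride, Et3N, toluene, rt; then 18, 80 °C
Reagents that add atoms: 2,4,6‑trichlorobenzoyl chloride, O=C(Cl)c1c(Cl)cc(Cl)cc1Cl
Why: Yamaguchi‑type mixed‑anhydride esterification run without a nucleophilic catalyst is the usual way to make angelates without Z‑to‑E isomerisation and should acylate the remaining secondary C10 hydroxyl with retention, the tertiary C4 hydroxyl staying free.

**Compound list**
1 | 3‑(trimethylsilyl)prop‑2‑ynal | C[Si](C)(C)C#CC=O | starting material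
2 | tributyl(2‑methylprop‑2‑en‑1‑yl)stannane | C=C(C)C[Sn](CCCC)(CCCC)CCCC | starting material
3 | (3S)‑5‑methyl‑1‑(trimethylsilyl)hex‑5‑en‑1‑yn‑3‑ol | C=C(C)C[C@H](O)C#C[Si](C)(C)C | intermediate
4 | (3S)‑3‑[(tert‑butyldimethylsilyl)oxy]‑5‑methyl‑1‑(trimethylsilyl)hex‑5‑en‑1‑yne | C=C(C)C[C@H](O[Si](C)(C)C(C)(C)C)C#C[Si](C)(C)C | intermediate
5 | (3S)‑3‑[(tert‑butyldimethylsilyl)oxy]‑5‑methylhex‑5‑en‑1‑yne | C=C(C)C[C@H](O[Si](C)(C)C(C)(C)C)C#C | intermediate
6 | acrolein | C=CC=O | starting material
7 | (3R,6S)‑6‑[(tert‑butyldimethylsilyl)oxy]‑8‑methylnona‑1,8‑dien‑4‑yn‑3‑ol | C=C[C@@H](O)C#C[C@@H](O[Si](C)(C)C(C)(C)C)CC(C)=C | intermediate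
8 | hexacarbonyldicobalt complex of 7 | C=C[C@@H](O)C12[Co]3(=C=O)(=C=O)(=C=O)[Co]1(=C=O)(=C=O)(=C=O)C23[C@@H](O[Si](C)(C)C(C)(C)C)CC(C)=C | intermediate
9 | hexacarbonyldicobalt complex of (1R,4S)‑4‑[(tert‑butyldimethylsilyl)oxy]‑6‑methylcyclohept‑6‑en‑2‑yn‑1‑ol | O[C@@H]1C=C(C)C[C@H](O[Si](C)(C)C(C)(C)C)C23[Co]4(=C=O)(=C=O)(=C=O)[Co]2(=C=O)(=C=O)(=C=O)C134 | intermediate
10 | chloro(ethenyl)dimethylsilane | C=C[Si](C)(C)Cl | starting material
11 | ethenyldimethylsilyl ether of 9 | C=C[Si](C)(C)O[C@@H]1C=C(C)C[C@H](O[Si](C)(C)C(C)(C)C)C23[Co]4(=C=O)(=C=O)(=C=O)[Co]2(=C=O)(=C=O)(=C=O)C134 | intermediate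
12 | siloxane tricycle (enone of 13 with an O–SiMe2 bridge from the C10 oxygen to C2; 2S,6S,10R) | C[Si]1(C)O[C@@H]2C=C(C)C[C@H](O[Si](C)(C)C(C)(C)C)C3=C2[C@@H]1CC3=O | intermediate
13 | (4R,8S)‑8‑[(tert‑butyldimethylsilyl)oxy]‑4‑hydroxy‑6‑methyl‑3,4,7,8‑tetrahydroazulen‑1(2H)‑one | O[C@@H]1C=C(C)C[C@H](O[Si](C)(C)C(C)(C)C)C2=C1CCC2=O | intermediate
14 | C4 trimethylsilyl enol ether and C10 trimethylsilyl ether of 15 (1S,6S,10R) | C[Si](C)(C)O[C@@H]1C=C(C)C[C@H](O[Si](C)(C)C(C)(C)C)C2=C(O[Si](C)(C)C)CC[C@]12C | intermediate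
15 | (3aS,4R,8S,8aS)‑8‑[(tert‑butyldimethylsilyl)oxy]‑4‑hydroxy‑3a,6‑dimethyl‑3,3a,4,7,8,8a‑hexahydroazulen‑1(2H)‑one | O[C@@H]1C=C(C)C[C@H](O[Si](C)(C)C(C)(C)C)[C@@H]2[C@]1(C)CCC2=O | intermediate
16 | (1S,4R,5S,6S,10R)‑6‑O‑(tert‑butyldimethylsilyl)dauc‑8‑ene‑4,6,10‑triol | O[C@@H]1C=C(C)C[C@H](O[Si](C)(C)C(C)(C)C)[C@@H]2[C@]1(C)CC[C@@]2(O)C(C)C | intermediate
17 | (1S,4R,5S,6S,10R)‑dauc‑8‑ene‑4,6,10‑triol | O[C@@H]1C=C(C)C[C@H](O)[C@@H]2[C@]1(C)CC[C@@]2(O)C(C)C | intermediate
18 | (1S,4R,5S,6S,10R)‑6‑O‑benzoyldauc‑8‑ene‑4,6,10‑triol | O[C@@H]1C=C(C)C[C@H](OC(=O)c2ccccc2)[C@@H]2[C@]1(C)CC[C@@]2(O)C(C)C | intermediate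
19 | angelic acid, (2Z)‑2‑methylbut‑2‑enoic acid | C/C=C(/C)C(=O)O | starting material
20 | angelic 2,4,6‑trichlorobenzoic anhydride | C/C=C(/C)C(=O)OC(=O)c1c(Cl)cc(Cl)cc1Cl | intermediate
21 | (1S,4R,5S,6S,10R)‑10‑O‑angeloyl‑6‑O‑benzoyldauc‑8‑ene‑4,6,10‑triol | C/C=C(/C)C(=O)O[C@@H]1C=C(C)C[C@H](OC(=O)c2ccccc2)[C@@H]2[C@]1(C)CC[C@@]2(O)C(C)C | target

Total step count: 13. Longest linear sequence: 13 steps (from 1).

**Steps most likely to fail**

Step 8. Insertion of the weakly coordinating vinylsilane at a cluster flanked by two branched carbons may be slow. Thermal decomplexation or loss of a propargylic oxygen substituent could then overtake the cycloaddition. The fallback inverts the ring order; it sets out from 7 and comes back at 13.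
- Silylation of 7 with 10 (imidazole, CH2Cl2) gives the open‑chain vinylsilyl ether F1.
- Co2(CO)8 in CH2Cl2 gives its hexacarbonyldicobalt complex F2.
- Heating F2 in MeCN–H2O at 80 °C runs the same tethered Pauson–Khand reaction on an unstrained open‑chain alkyne, the substrate class for which it is established.
- This passes through the bicyclic siloxane F3, whose silicon‑bearing carbon is of no consequence, and should give the monocyclic cyclopentenone F4.
- Ring‑closing metathesis of F4 with second‑generation Grubbs catalyst then joins the two arms, which are held cis on the enone, to give 13.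

Step 9. Facial selectivity in the protonation of C5 may be poor, or the trans‑fused ketone may epimerise to the cis‑fused one. The fallback replaces substrate control by reagent control; it sets out from 13 and comes back at 15.
- The cuprate addition is quenched with allyl chloroformate instead of TMSCl, which gives the C4 allyl enol carbonate / C10 allyl carbonate F5.
- Pd(OAc)2, the matched enantiomer of t‑BuPHOX and HCO2H in dioxane at 40 °C then effect decarboxylative asymmetric protonation of the enol carbonate.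
- The same conditions remove the C10 allyl carbonate, so that C5 is protonated under ligand control and 15 is reached.

Step 10. The hindered ketone may enolise, with epimerisation at C5 or loss of the C6 silyloxy group, and the secondary Grignard reagent may reduce it by β‑hydride transfer. The fallback sets out from 15 and comes back at 16.
- Isopropenylmagnesium bromide with CeCl3 in THF at −78 °C, a smaller sp2 nucleophile that cannot transfer a β‑hydride, should add from the same α face to give the isopropenyl carbinol F6.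
- Hydrogenation with RhCl(PPh3)3 and H2 in benzene should saturate only the 1,1‑disubstituted alkene and leave the trisubstituted C8=C9 bond, giving 16.

**Further compounds**
F1 | step 8 | (3R,6S)‑6‑[(tert‑butyldimethylsilyl)oxy]‑3‑[(ethenyldimethylsilyl)oxy]‑8‑methylnona‑1,8‑dien‑4‑yne | C=C[C@@H](O[Si](C)(C)C=C)C#C[C@@H](O[Si](C)(C)C(C)(C)C)CC(C)=C
F2 | step 8 | hexacarbonyldicobalt complex of F1 | C=C[C@@H](O[Si](C)(C)C=C)C12[Co]3(=C=O)(=C=O)(=C=O)[Co]1(=C=O)(=C=O)(=C=O)C23[C@@H](O[Si](C)(C)C(C)(C)C)CC(C)=C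
F3 | step 8 | bicyclic siloxane (2‑oxa‑3‑silabicyclo[3.3.0]octenone bearing the vinyl group and the C6 side chain) | C=C[C@H]1O[Si](C)(C)C2CC(=O)C([C@@H](O[Si](C)(C)C(C)(C)C)CC(C)=C)=C12
F4 | step 8 | 2‑[(1S)‑1‑[(tert‑butyldimethylsilyl)oxy]‑3‑methylbut‑3‑en‑1‑yl]‑3‑[(1R)‑1‑hydroxyprop‑2‑en‑1‑yl]cyclopent‑2‑en‑1‑one | C=C[C@@H](O)C1=C([C@@H](O[Si](C)(C)C(C)(C)C)CC(C)=C)C(=O)CC1
F5 | step 9 | C4 allyl enol carbonate and C10 allyl carbonate of 15 (1S,6S,10R) | C=CCOC(=O)O[C@@H]1C=C(C)C[C@H](O[Si](C)(C)C(C)(C)C)C2=C(OC(=O)OCC=C)CC[C@]12C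
F6 | step 10 | (1S,4S,5S,6S,10R)‑6‑O‑(tert‑butyldimethylsilyl)dauca‑8,11‑diene‑4,6,10‑triol | O[C@@H]1C=C(C)C[C@H](O[Si](C)(C)C(C)(C)C)[C@@H]2[C@]1(C)CC[C@@]2(O)C(C)=C
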